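**Assumption (remark on the chemistry):** 26 has no stereocentre, so no configuration has to be set. The only stereogenic elements on the way (the double bond of 9, the bridgeheads of 23) are erased, and 9 is therefore carried as an E/Z mixture.

## The problem

Target 26 is a 19-membered macrocyclic bis(bibenzyl). Four benzene rings form a closed loop through two CH2CH2 bridges (ring A to ring D, ring B to ring C) and two diaryl ether oxygens (ring A–O–ring B, ring C–O–ring D). Ring A carries OMe with the ether oxygen ortho and the bridge para to it; ring B is para-linked; ring C carries a free OH ortho to its ether oxygen and para to its bridge; ring D is meta-linked. There is no stereocentre, so nothing can or need be relayed. The difficulties are the closure of the large ring, two aryl C–O bonds on electron-rich, non-activated rings, and the distinction of four phenolic oxygens (one methylated, one free, two arylated). The finished molecule is robust apart from its oxidisable electron-rich rings and benzylic positions. The fragile functions are the ones needed on the way: an aryl ethynyl ether (acid, nucleophiles, concentration), a 2-pyrone (bases, nucleophiles) and the acidic CH2 between ring C and a ketone. These must be introduced late and under near-neutral conditions. The enabling feature is ring B: it bears only the ether oxygen at C1 and a carbon chain at C4, with four CH positions. This is the pattern produced when the C3–C6 diene of a 5-acyl-2-pyrone takes up the two carbons of an ynol ether and loses CO2. Because ring B lies in the macrocycle, building it from two chain ends also closes the 19-membered ring.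

## Retrosynthesis

**26 from 24.** The last operation is a change of oxidation level and protection only. The benzylic CH2 next to ring B is traced to the ketone of 24 and the ring C phenol to its methoxymethyl (MOM) ether. The ketone is the group that activates the pyrone in the key step, and it sits para to the aryloxy donor on ring B, the situation in which ionic hydrogenation (Et3SiH, CF3CO2H) works best. The same acid removes the MOM group, so one step suffices. A benzyl ether on ring C was set aside because hydrogenation is needed earlier (step 6) and must leave the ring C oxygen protected.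

**24 from 22 (key disconnection).** The C1–C6 and C2–C3 bonds of ring B are cut, together with a notional CO2 bridge. This opens both ring B and the macrocycle and leads to open-chain 22, which has an ethynyl ether on the ring A oxygen and a 5-(arylacetyl)-2-pyrone on the ring C side chain. Compared with an Ullmann or Wittig macrocyclisation, no aryl C–O bond has to be formed in the ring-closing event, and the A–B diaryl ether arises without copper. The forward reaction must be regioselective (oxygen para to the acyl carbon) and must cyclise faster than it oligomerises. It passes through bridged lactone 23.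

**22 from 18 and 20.** The bond between the ketone carbon and the ring C benzylic carbon is cut. The benzylic carbon becomes the nucleophile (benzylzinc chloride 21 from chloride 18) and the pyrone carboxyl the electrophile (coumaloyl chloride 20 from coumalic acid 19). An organozinc is chosen because it is too weakly basic and nucleophilic to attack the pyrone ring or the alkyne C–H, and zerovalent palladium directs it to the acid chloride. The forward step must stop at the ketone.

**18 from 11 via 16, 13 and 12.** The two alkyne carbons are removed from the ring A oxygen: ethynyl ether 16 comes from (E)-1,2-dichlorovinyl ether 13 by elimination and chlorine–lithium exchange, and the dichlorovinyl ether 12 from phenol 11 and trichloroethylene. The order is dictated by functional group tolerance. The phenol is vinylated while ring C still carries its ester (no alcohol competes), the ester is reduced to alcohol 13 before n-BuLi is used, and the chloride 18 is made from alcohol 16 only after the organolithium step.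

**11 from 7 and 4 via 9.** The ring A–ring D ethano bridge is cut as a double bond (Wittig reaction of phosphonium salt 7 with aldehyde 4 to give stilbene 9), and the ring A phenol is traced to a benzyl ether. One hydrogenation then saturates the bridge and frees the only phenol in the molecule at the moment it is needed. This is why the ring C oxygen carries MOM and the ring A oxygen benzyl. Making the C–D ether before the bridge avoids having to distinguish two phenols on an A–D bibenzyl.

**4 from 2 and 3; 7 from 5 via 6; 2 from 1.** The ring C carbon–oxygen bond of the C–D ether is cut to bromide 2 and 3-hydroxybenzaldehyde 3 (Ullmann coupling). The ester on ring C and the aldehyde on ring D are at different oxidation levels, so only ring D reacts in the Wittig step. Bromide 2 is the MOM ether of commercial methyl 3-bromo-4-hydroxybenzoate 1. Phosphonium salt 7 comes in two steps from commercial 3-(benzyloxy)-4-methoxybenzaldehyde 5 (the benzyl ether of isovanillin) through alcohol 6.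

## Roads not taken

**Alternative 1:** oxidative phenol coupling to close the ring at the ring C carbon–oxygen bond. The open-chain bis(bibenzyl) A1 carries a 2,6-dibromophenol as ring C and a 2,4,6-tribromophenol as ring D. Tl(NO3)3 (trivalent thallium) would oxidise ring C, the ring D oxygen would attack a brominated ortho carbon, and zinc work-up would expel that bromine to give tetrabromo macrocycle A2. Hydrogenolysis of four C–Br bonds would then give 26.
- Merits: this reaction type is established for macrocyclic diaryl ethers of ortho-halogenated phenols, it runs at room temperature, and it closes the ring at a late stage. In precedent it is clearly ahead of the chosen plan, whose key step has no direct model.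
- Weak points: five bromine atoms are installed only to be removed; both ring C and ring D are bromophenols, so which ring is oxidised and which acts as nucleophile is not secured by the structure; a toxic heavy metal is used in stoichiometric amount. The ring A–ring B ether and both bridges still need conventional construction, with bromination placed after any hydrogenation.
- Comparison: the chosen plan offers fewer steps, no halogen traffic, and a regiochemistry fixed by orbital polarisation rather than by blocking groups.

**Alternative 2:** ring D made by a Diels–Alder reaction on a macrocycle that already exists. Macrocyclic 4-aryloxy-6-alkyl-2-pyrone A3 would add phenyl vinyl sulfone A5 across C3 and C6 and lose CO2 and benzenesulfinic acid to give the O-benzyl target A4, one hydrogenolysis away from 26.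
- Merits: the dienophile is a separate reagent and can be used in excess, so the cycloaddition has no effective-molarity problem, which is a real advantage over the chosen key step. No ketone has to be removed afterwards.
- Weak points: the strategic step does not close the macrocycle. A3 needs its own 19-membered ring closure with a base-sensitive pyrone in place. The 4-aryloxy pyrone has to come from O-arylation of an ambident 4-hydroxypyrone by a non-activated ring C halide. A 4-oxygenated 2-pyrone is also a sluggish diene toward an electron-poor dienophile.
- Comparison: the chosen plan solves ring formation and macrocyclisation in one event, at the price of an untested intramolecular rate.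

**Alternative 3:** the ring A carbon–oxygen bond formed at the sp3 level. In the open-chain epoxy ketone A6 the ring B phenoxide would open the 2,3-epoxycyclohexanone at the carbon alpha to the carbonyl, and loss of water would give macrocyclic 2-aryloxycyclohexenone A7.
- Merits: the ring closes by SN2 displacement at a carbon activated by the ketone, a known intermolecular reaction of phenols with such epoxides, and no transition metal is needed.
- Weak points: a phenoxide must attack a secondary, hindered carbon in a macrocyclisation while enolisation and attack at the beta carbon compete. A6 carries three stereocentres of no use. After ring closure, ring A must still be dehydrogenated to phenol A8 in a molecule with two oxidisable ethano bridges, methylated to A4 and debenzylated.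
- Comparison: that is three steps after the key step against one in the chosen plan, which delivers ring B already aromatic and correctly substituted. Alternative 3 has the better-grounded bond-forming event; the chosen plan has the shorter and cleaner endgame.

Key step: step 13

## Route

Step 1
Reactants: 1 methyl 3-bromo-4-hydroxybenzoate
Product: 2 methyl 3-bromo-4-(methoxymethoxy)benzoate
Conditions: MOMCl, i-Pr2NEt, CH2Cl2, 0 °C to rt
Reagents that add atoms: chloromethyl methyl ether, COCCl
Why: O-alkylation of the phenol to its MOM acetal; this group should survive the hydrogenation of step 6, the bases and organometallics of steps 2 to 12 and the heat of step 13, and it falls in the acid of step 14.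

Step 2
Reactants: 2 methyl 3-bromo-4-(methoxymethoxy)benzoate; 3 3-hydroxybenzaldehyde
Product: 4 methyl 3-(3-formylphenoxy)-4-(methoxymethoxy)benzoate
Conditions: CuI (10 mol %), N,N-dimethylglycine hydrochloride, Cs2CO3, 1,4-dioxane, 100 °C
Reagents that add atoms: none
Why: Ullmann diaryl ether coupling with monovalent copper and an amino acid ligand, a system that accepts ortho-alkoxy aryl bromides, esters and aldehydes; the aldehyde of 3 has no alpha hydrogen and the ortho acetal oxygen can assist by chelation.

Step 3
Reactants: 5 3-(benzyloxy)-4-methoxybenzaldehyde
Product: 6 [3-(benzyloxy)-4-methoxyphenyl]methanol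
Conditions: NaBH4, MeOH, 0 °C
Reagents that add atoms: none
Why: Borohydride reduction of an aromatic aldehyde; no other reducible group is present.

Step 4
Reactants: 6 [3-(benzyloxy)-4-methoxyphenyl]methanol
Product: 7 {[3-(benzyloxy)-4-methoxyphenyl]methyl}triphenylphosphonium bromide
Conditions: Ph3P·HBr, MeCN, reflux
Reagents that add atoms: triphenylphosphine hydrobromide, [Br-].c1ccc(cc1)[PH+](c1ccccc1)c1ccccc1
Why: Direct conversion of an electron-rich benzylic alcohol into its phosphonium salt; the para-methoxy benzylic cation forms readily under the mildly acidic salt and is captured by PPh3, while the aryl benzyl ether should not be cleaved.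

Step 5
Reactants: 7 {[3-(benzyloxy)-4-methoxyphenyl]methyl}triphenylphosphonium bromide; 4 methyl 3-(3-formylphenoxy)-4-(methoxymethoxy)benzoate
Product: 9 methyl 3-(3-{2-[3-(benzyloxy)-4-methoxyphenyl]ethenyl}phenoxy)-4-(methoxymethoxy)benzoate (E/Z mixture), via benzylidene phosphorane 8 (not isolated)
Conditions: NaN(SiMe3)2, THF, 0 °C; then 4, 0 °C to rt
Reagents that add atoms: none
Why: Wittig olefination with a semi-stabilised benzylide, which reacts with the aldehyde and not with the methyl ester at this temperature; the alkene geometry is irrelevant because the double bond is reduced next.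

Step 6
Reactants: 9 methyl 3-(3-{2-[3-(benzyloxy)-4-methoxyphenyl]ethenyl}phenoxy)-4-(methoxymethoxy)benzoate
Product: 11 methyl 3-{3-[2-(3-hydroxy-4-methoxyphenyl)ethyl]phenoxy}-4-(methoxymethoxy)benzoate, via O-benzyl bibenzyl 10 (not isolated)
Conditions: H2 (1 atm), Pd/C (10 wt %), EtOAc–THF, rt
Reagents that add atoms: none
Why: Catalytic hydrogenation saturates the stilbene and then hydrogenolyses the aryl benzyl ether, so the single free phenol appears on ring A when it is needed; MOM acetal, ester and diaryl ether are inert under neutral, non-alcoholic conditions.

Step 7
Reactants: 11 methyl 3-{3-[2-(3-hydroxy-4-methoxyphenyl)ethyl]phenoxy}-4-(methoxymethoxy)benzoate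
Product: 12 methyl 3-{3-[2-(3-{[(E)-1,2-dichloroethenyl]oxy}-4-methoxyphenyl)ethyl]phenoxy}-4-(methoxymethoxy)benzoate
Conditions: trichloroethylene, K2CO3, DMF, 70 °C
Reagents that add atoms: trichloroethylene, ClC=C(Cl)Cl
Why: Known O-dichlorovinylation of phenols: carbonate generates dichloroacetylene from trichloroethylene, the phenoxide adds, and anti protonation gives the E ether; no alcohol is present to compete and the ester is not touched.

Step 8
Reactants: 12 methyl 3-{3-[2-(3-{[(E)-1,2-dichloroethenyl]oxy}-4-methoxyphenyl)ethyl]phenoxy}-4-(methoxymethoxy)benzoate
Product: 13 [3-{3-[2-(3-{[(E)-1,2-dichloroethenyl]oxy}-4-methoxyphenyl)ethyl]phenoxy}-4-(methoxymethoxy)phenyl]methanol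
Conditions: i-Bu2AlH, CH2Cl2, −78 to 0 °C; Rochelle salt work-up
Reagents that add atoms: none
Why: Ester reduction with an aluminium hydride at low temperature, which leaves vinyl chlorides and the acetal alone; it is placed here because the ester would not survive the n-BuLi of step 9.

Step 9
Reactants: 13 [3-{3-[2-(3-{[(E)-1,2-dichloroethenyl]oxy}-4-methoxyphenyl)ethyl]phenoxy}-4-(methoxymethoxy)phenyl]methanol
Product: 16 [3-(3-{2-[3-(ethynyloxy)-4-methoxyphenyl]ethyl}phenoxy)-4-(methoxymethoxy)phenyl]methanol, via chloroethynyl ether lithium alkoxide 14 (not isolated), via dilithiated ethynyl ether 15 (not isolated)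
Conditions: n-BuLi (3.3 equiv), THF, −78 to −40 °C; then aq. NH4Cl, −78 °C
Reagents that add atoms: none
Why: Standard conversion of an aryl 1,2-dichlorovinyl ether into the ynol ether: after alkoxide formation, vinylic deprotonation and loss of chloride give chloroalkyne 14, chlorine–lithium exchange gives alkynide 15, and protonation gives the terminal ethynyl ether; at −78 °C lithiation ortho to the MOM group should be slow.

Step 10
Reactants: 16 [3-(3-{2-[3-(ethynyloxy)-4-methoxyphenyl]ethyl}phenoxy)-4-(methoxymethoxy)phenyl]methanol
Product: 18 4-(chloromethyl)-2-(3-{2-[3-(ethynyloxy)-4-methoxyphenyl]ethyl}phenoxy)-1-(methoxymethoxy)benzene, via benzylic mesylate 17 (not isolated)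
Conditions: MsCl, 2,4,6-collidine, LiCl, DMF, 0 °C to rt
Reagents that add atoms: lithium chloride, [Li+].[Cl-] (chlorine of 18); methanesulfonyl chloride, CS(=O)(=O)Cl (mesyl group of intermediate 17)
Why: Mesylation and chloride displacement in one flask under buffered, basic conditions, which the acid-sensitive ynol ether and acetal require; the para-alkoxybenzylic mesylate is displaced at once, and the chloride is used without chromatography.

Step 11
Reactants: 19 coumalic acid (2-oxo-2H-pyran-5-carboxylic acid)
Product: 20 2-oxo-2H-pyran-5-carbonyl chloride
Conditions: (COCl)2, DMF (cat.), CH2Cl2, rt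
Reagents that add atoms: oxalyl chloride, O=C(Cl)C(=O)Cl
Why: Acid chloride formation through the Vilsmeier-type chloroiminium catalyst; no nucleophile is present that could open the pyrone.

Step 12
Reactants: 18 4-(chloromethyl)-2-(3-{2-[3-(ethynyloxy)-4-methoxyphenyl]ethyl}phenoxy)-1-(methoxymethoxy)benzene; 20 2-oxo-2H-pyran-5-carbonyl chloride
Product: 22 5-{2-[3-(3-{2-[3-(ethynyloxy)-4-methoxyphenyl]ethyl}phenoxy)-4-(methoxymethoxy)phenyl]acetyl}-2H-pyran-2-one, via benzylzinc chloride 21 (not isolated)
Conditions: Zn dust, LiCl, THF, 25 °C; then added slowly to 20, Pd(PPh3)4 (5 mol %), THF, 0 °C to rt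
Reagents that add atoms: none
Why: LiCl-assisted zinc insertion into the benzylic chloride followed by acylation of the organozinc with an acid chloride under zerovalent palladium (Negishi-type ketone synthesis); the benzylzinc is too weakly basic to metalate the alkyne C–H or add to the pyrone, and inverse addition keeps it away from the acidic CH2 of the product.

Step 13
Reactants: 22 5-{2-[3-(3-{2-[3-(ethynyloxy)-4-methoxyphenyl]ethyl}phenoxy)-4-(methoxymethoxy)phenyl]acetyl}-2H-pyran-2-one
Product: 24 macrocyclic deoxybenzoin, the analogue of 26 with C=O in place of the CH2 attached to ring B and OCH2OCH3 in place of OH on ring C, via bridged lactone cycloadduct 23 (not isolated)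
Conditions: toluene (syringe-pump addition, final 0.001 M), BHT (cat.), 110 °C, Ar
Reagents that add atoms: none
Why: Proposed new method: the terminal alkyne carbon, the nucleophilic end of the ynol ether, bonds to pyrone C6 (delta to the lactone carbonyl and beta to the 5-acyl carbonyl) while the oxygen-bearing alkyne carbon bonds to C3, in an inverse-electron-demand [4+2] cycloaddition that gives bridged lactone 23, and irreversible retro-[4+2] loss of CO2 from 23 leaves benzene ring B. The closest known reaction type is the intermolecular Diels–Alder reaction of coumalates and related 5-acceptor 2-pyrones with ynamines and ynol ethers, which gives para-donor benzoates after loss of CO2; a macrocyclising version has not been described. Ring B, a six-membered carbocycle, closes by the cycloaddition–cycloreversion pair, and the 19-membered ring closes in the same event as a type 2 intramolecular Diels–Alder reaction whose tether runs from the C5 acyl group through ring C, ring D and ring A to the ynol oxygen. No stereocentre is formed in 24, and the two bridgehead centres of 23 vanish with the CO2. The step needs para and not meta placement of oxygen and acyl carbon on ring B, which is secured by matching the largest HOMO coefficient (alkyne CH) with the largest LUMO coefficient (C6). It also needs cyclisation ahead of oligomerisation, which slow addition to millimolar concentration should secure. An aryl ynol ether has no beta hydrogen for the retro-ene fragmentation to a ketene that limits alkyl ynol ethers on heating, and at this dilution polymerisation of the alkyne is slow, so the intramolecular cycloaddition should be the main pathway open to 22.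

Step 14
Reactants: 24 macrocyclic deoxybenzoin MOM ether
Product: 26 target macrocycle CNP0132125.0, via macrocyclic phenol ketone 25 (not isolated)
Conditions: Et3SiH (excess), CF3CO2H–CH2Cl2, 0 °C to rt
Reagents that add atoms: none
Why: Ionic hydrogenation of an aryl ketone: protonation and hydride transfer give the benzylic alcohol, ionisation gives a cation stabilised by the para aryloxy group of ring B, and a second hydride transfer gives CH2; the same acid cleaves the phenolic MOM acetal first, and the silane reduces the methoxymethyl cation before it can alkylate the electron-rich rings.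

## Compound list

1 | methyl 3-bromo-4-hydroxybenzoate | COC(=O)c1ccc(O)c(Br)c1 | starting material
2 | methyl 3-bromo-4-(methoxymethoxy)benzoate | COCOc1ccc(cc1Br)C(=O)OC | intermediate
3 | 3-hydroxybenzaldehyde | O=Cc1cccc(O)c1 | starting material
4 | methyl 3-(3-formylphenoxy)-4-(methoxymethoxy)benzoate | COCOc1ccc(cc1Oc1cccc(C=O)c1)C(=O)OC | intermediate
5 | 3-(benzyloxy)-4-methoxybenzaldehyde (benzyl ether of isovanillin) | COc1ccc(C=O)cc1OCc1ccccc1 | starting material
6 | [3-(benzyloxy)-4-methoxyphenyl]methanol | COc1ccc(CO)cc1OCc1ccccc1 | intermediate
7 | {[3-(benzyloxy)-4-methoxyphenyl]methyl}triphenylphosphonium bromide | COc1ccc(C[P+](c2ccccc2)(c2ccccc2)c2ccccc2)cc1OCc1ccccc1.[Br-] | intermediate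
8 | [3-(benzyloxy)-4-methoxybenzylidene]triphenylphosphorane (ylide of 7) | COc1ccc(C=P(c2ccccc2)(c2ccccc2)c2ccccc2)cc1OCc1ccccc1 | intermediate (not isolated)
9 | methyl 3-(3-{2-[3-(benzyloxy)-4-methoxyphenyl]ethenyl}phenoxy)-4-(methoxymethoxy)benzoate, E/Z mixture | COCOc1ccc(cc1Oc1cccc(C=Cc2ccc(OC)c(OCc3ccccc3)c2)c1)C(=O)OC | intermediate
10 | methyl 3-(3-{2-[3-(benzyloxy)-4-methoxyphenyl]ethyl}phenoxy)-4-(methoxymethoxy)benzoate | COCOc1ccc(cc1Oc1cccc(CCc2ccc(OC)c(OCc3ccccc3)c2)c1)C(=O)OC | intermediate (not isolated)
11 | methyl 3-{3-[2-(3-hydroxy-4-methoxyphenyl)ethyl]phenoxy}-4-(methoxymethoxy)benzoate | COCOc1ccc(cc1Oc1cccc(CCc2ccc(OC)c(O)c2)c1)C(=O)OC | intermediate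
12 | methyl 3-{3-[2-(3-{[(E)-1,2-dichloroethenyl]oxy}-4-methoxyphenyl)ethyl]phenoxy}-4-(methoxymethoxy)benzoate | COCOc1ccc(cc1Oc1cccc(CCc2ccc(OC)c(O/C(Cl)=C\Cl)c2)c1)C(=O)OC | intermediate
13 | [3-{3-[2-(3-{[(E)-1,2-dichloroethenyl]oxy}-4-methoxyphenyl)ethyl]phenoxy}-4-(methoxymethoxy)phenyl]methanol | COCOc1ccc(CO)cc1Oc1cccc(CCc2ccc(OC)c(O/C(Cl)=C\Cl)c2)c1 | intermediate
14 | lithium alkoxide of the chloroethynyl ether derived from 13 | [Li]OCc1ccc(OCOC)c(Oc2cccc(CCc3ccc(OC)c(OC#CCl)c3)c2)c1 | intermediate (not isolated)
15 | dilithiated ethynyl ether (lithium alkynide and lithium alkoxide) | [Li]OCc1ccc(OCOC)c(Oc2cccc(CCc3ccc(OC)c(OC#C[Li])c3)c2)c1 | intermediate (not isolated)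
16 | [3-(3-{2-[3-(ethynyloxy)-4-methoxyphenyl]ethyl}phenoxy)-4-(methoxymethoxy)phenyl]methanol | COCOc1ccc(CO)cc1Oc1cccc(CCc2ccc(OC)c(OC#C)c2)c1 | intermediate
17 | methanesulfonate of 16 | COCOc1ccc(COS(C)(=O)=O)cc1Oc1cccc(CCc2ccc(OC)c(OC#C)c2)c1 | intermediate (not isolated)
18 | 4-(chloromethyl)-2-(3-{2-[3-(ethynyloxy)-4-methoxyphenyl]ethyl}phenoxy)-1-(methoxymethoxy)benzene | COCOc1ccc(CCl)cc1Oc1cccc(CCc2ccc(OC)c(OC#C)c2)c1 | intermediate
19 | coumalic acid (2-oxo-2H-pyran-5-carboxylic acid) | O=C(O)c1ccc(=O)oc1 | starting material
20 | 2-oxo-2H-pyran-5-carbonyl chloride | O=C(Cl)c1ccc(=O)oc1 | intermediate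
21 | benzylzinc chloride derived from 18 | COCOc1ccc(C[Zn]Cl)cc1Oc1cccc(CCc2ccc(OC)c(OC#C)c2)c1 | intermediate (not isolated)
22 | 5-{2-[3-(3-{2-[3-(ethynyloxy)-4-methoxyphenyl]ethyl}phenoxy)-4-(methoxymethoxy)phenyl]acetyl}-2H-pyran-2-one | C#COc1cc(CCc2cccc(Oc3cc(CC(=O)c4ccc(=O)oc4)ccc3OCOC)c2)ccc1OC | intermediate
23 | bridged lactone cycloadduct: 2-oxabicyclo[2.2.2]octa-5,7-dien-3-one embedded in the macrocycle, ring A oxygen on one alkene carbon, arylacetyl group on the other alkene; racemic, transient | COc1ccc2cc1OC3=CC4OC(=O)C3C=C4C(=O)Cc1ccc(OCOC)c(c1)Oc1cccc(c1)CC2 | intermediate (not isolated)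
24 | macrocyclic deoxybenzoin: 26 with C=O in place of the CH2 attached to ring B and OCH2OCH3 in place of OH on ring C | COc1ccc2cc1Oc1ccc(cc1)C(=O)Cc1ccc(OCOC)c(c1)Oc1cccc(c1)CC2 | intermediate
25 | macrocyclic phenol ketone: 24 without the MOM group | COc1ccc2cc1Oc1ccc(cc1)C(=O)Cc1ccc(O)c(c1)Oc1cccc(c1)CC2 | intermediate (not isolated)
26 | CNP0132125.0, 19-membered bis(bibenzyl) with OMe on ring A and OH on ring C | COc1ccc2cc1Oc1ccc(cc1)CCc1ccc(O)c(c1)Oc1cccc(c1)CC2 | target

## Step count and risks

Total: 14 steps. Longest linear sequence: 11 steps (steps 1, 2, 5, 6, 7, 8, 9, 10, 12, 13, 14, starting from 1).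

**Step 13 (key step, proposed new method).** The most likely failure is a slow intramolecular cycloaddition. The effective molarity of a 19-membered closure is low, so at temperatures the ynol ether tolerates the reaction may lag behind oligomerisation, hydration of the alkyne by adventitious water, or enol-mediated decomposition of the acylpyrone. The meta mode of addition could also compete if the tether strains the para transition state.

The fallback uses only known chemistry, sets out from 16 and returns at 26. Ethynyl ether 16 is heated with an excess of methyl coumalate in toluene, the known intermolecular reaction, which should give through the bridged lactone cycloadduct F1 the methyl 4-aryloxybenzoate F2. LiAlH4 reduces it to the diol F3, and MnO2 oxidises both benzylic alcohols to the dialdehyde F4. McMurry coupling with low-valent titanium (TiCl4, Zn, pyridine, THF, reflux, high dilution), a closure known for macrocyclic bis(bibenzyl)s, gives the macrocyclic stilbene F5. Hydrogenation over Pd/C gives the MOM ether of the target F6, and HCl in MeOH gives 26.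

**Step 12.** What may go wrong is Wurtz-type homocoupling or protonation of the electron-rich benzylzinc during insertion, interception of the acylpalladium species by the terminal alkyne C–H, or attack of the organozinc on the very electrophilic acid chloride–pyrone system beyond the ketone stage. The fallback replaces the acid chloride by a thioester and sets out from 20 and 21, returning at 22. Treatment of 20 with EtSH and pyridine at −20 °C gives S-ethyl 2-oxo-2H-pyran-5-carbothioate F7, which is inert to the organozinc without catalyst. It is coupled with 21 under PdCl2(PPh3)2 in THF–toluene at rt (Fukuyama ketone synthesis) to give 22.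

**Step 14.** Possible failures are transannular Friedel–Crafts alkylation of ring A or ring C by the benzylic cation, alkylation by the methoxymethyl cation, or stalling at the alcohol or stilbene stage. The fallback separates the events and sets out from 24, returning at 26. NaBH4 in THF–MeOH gives the racemic macrocyclic benzylic alcohol F8. Hydrogenolysis over Pd/C in MeOH containing HCl then removes the benzylic hydroxyl and, through the acid, the MOM group, giving 26.

**Step 2.** The bromide is flanked by an ortho alkoxy group and is not activated, so oxidative addition to copper may be slow, and at 100 °C the phenoxide aldehyde may degrade or the bromide may be reduced. The fallback inverts the polarity at ring C and sets out from 2, returning at 4. Miyaura borylation (B2pin2, PdCl2(dppf), KOAc, dioxane, 80 °C) gives the pinacol boronate F9. NaIO4 and NH4OAc in aqueous acetone give the boronic acid F10. Chan–Lam coupling of F10 with 3 (Cu(OAc)2, divalent copper, pyridine, 4 Å sieves, CH2Cl2, air, rt) gives 4.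

## Further compounds

F1 | step 13 | bridged lactone cycloadduct of 16 with methyl coumalate (racemic, not isolated) | COC(=O)C1=CC2C(=O)OC1C=C2Oc1cc(CCc2cccc(Oc3cc(CO)ccc3OCOC)c2)ccc1OC
F2 | step 13 | methyl 4-{5-[2-(3-{5-(hydroxymethyl)-2-(methoxymethoxy)phenoxy}phenyl)ethyl]-2-methoxyphenoxy}benzoate | COC(=O)c1ccc(cc1)Oc1cc(CCc2cccc(Oc3cc(CO)ccc3OCOC)c2)ccc1OC
F3 | step 13 | diol: F2 with CH2OH in place of the ester | OCc1ccc(cc1)Oc1cc(CCc2cccc(Oc3cc(CO)ccc3OCOC)c2)ccc1OC
F4 | step 13 | dialdehyde: F3 with both CH2OH groups oxidised to CHO | O=Cc1ccc(cc1)Oc1cc(CCc2cccc(Oc3cc(C=O)ccc3OCOC)c2)ccc1OC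
F5 | step 13 | macrocyclic stilbene (E/Z mixture), CH=CH between ring B and ring C, MOM on ring C | COc1ccc2cc1Oc1ccc(cc1)C=Cc1ccc(OCOC)c(c1)Oc1cccc(c1)CC2
F6 | step 13 | MOM ether of 26 | COc1ccc2cc1Oc1ccc(cc1)CCc1ccc(OCOC)c(c1)Oc1cccc(c1)CC2
F7 | step 12 | S-ethyl 2-oxo-2H-pyran-5-carbothioate | CCSC(=O)c1ccc(=O)oc1
F8 | step 14 | macrocyclic benzylic alcohol (racemic): 24 with CH(OH) in place of C=O | COc1ccc2cc1Oc1ccc(cc1)C(O)Cc1ccc(OCOC)c(c1)Oc1cccc(c1)CC2
F9 | step 2 | methyl 4-(methoxymethoxy)-3-(4,4,5,5-tetramethyl-1,3,2-dioxaborolan-2-yl)benzoate | COCOc1ccc(cc1B1OC(C)(C)C(C)(C)O1)C(=O)OC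
F10 | step 2 | [5-(methoxycarbonyl)-2-(methoxymethoxy)phenyl]boronic acid | COCOc1ccc(cc1B(O)O)C(=O)OC
A1 | alternative 1 | open-chain bis(bibenzyl) with 2,6-dibromophenol ring C and 2,4,6-tribromophenol ring D | COc1ccc(CCc2c(Br)c(O)c(Br)cc2Br)cc1Oc1ccc(CCc2cc(Br)c(O)c(Br)c2)cc1
A2 | alternative 1 | tetrabromo macrocycle | COc1ccc2cc1Oc1ccc(cc1)CCc1cc(Br)c(O)c(c1)Oc1c(Br)cc(Br)c(c1Br)CC2
A3 | alternative 2 | macrocyclic 4-aryloxy-6-alkyl-2-pyrone in place of ring D, benzyl ether on ring C | COc1ccc2cc1Oc1ccc(cc1)CCc1ccc(OCc3ccccc3)c(c1)Oc1cc(=O)oc(c1)CC2
A4 | alternative 2 | O-benzyl ether of 26 | COc1ccc2cc1Oc1ccc(cc1)CCc1ccc(OCc3ccccc3)c(c1)Oc1cccc(c1)CC2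
A5 | alternative 2 | phenyl vinyl sulfone | C=CS(=O)(=O)c1ccccc1
A6 | alternative 3 | open-chain 4-substituted 2,3-epoxycyclohexanone with free ring B phenol (mixture of diastereomers) | O=C1CCC(CCc2cccc(Oc3cc(CCc4ccc(O)cc4)ccc3OCc3ccccc3)c2)C2OC12
A7 | alternative 3 | macrocyclic 2-aryloxycyclohexenone (racemic, one enantiomer drawn) | O=C1CC[C@H]2C=C1Oc1ccc(cc1)CCc1ccc(OCc3ccccc3)c(c1)Oc1cccc(c1)CC2
A8 | alternative 3 | macrocyclic ring A phenol: A4 with OH in place of OMe | Oc1ccc2cc1Oc1ccc(cc1)CCc1ccc(OCc3ccccc3)c(c1)Oc1cccc(c1)CC2
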